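**Retrosynthetic overview**
- The stearate is put on last. The quaternary ether carbon C-1 (dienyl + CH2OH) comes from a lactone carbonyl by methylenation, enol-ether epoxidation and dienylalane opening.
- The nine-membered ring is formed second, by ring-closing metathesis between the vinyl group of the linalool unit and an allyl terminus on a trans-fused γ-lactone.
- The γ-lactone is the first ring. Its C-10a–C-3a bond, both ring-fusion stereocenters and the exocyclic methylene come from one Ireland–Claisen [3,3] rearrangement.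
- The Claisen ester is made from a C7 acid derived from (S)-linalool (tertiary carbinol bought) and an allylic alcohol from (S)-glyceraldehyde acetonide; the dioxolane steers the facial course and is then cut back to the ring CH2O.
- Ring order: five-membered lactone, then cyclononene; the lactone is then converted into the tetrahydrofuran.

Assumption: (S)-(+)-linalool and (S)-glyceraldehyde acetonide are bought in high ee; ring locants follow cyclonona[c]furan numbering (target = 1R,3aR,8S,10aS).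

**Step 1**
Reactants: 1 (S)-(+)-linalool
Product: 2 (3S)-3,7-dimethyl-3-(triethylsilyloxy)octa-1,6-diene
Conditions: Et3SiOTf, 2,6-lutidine, CH2Cl2, −78 → 0 °C
Reagents that add atoms: triethylsilyl trifluoromethanesulfonate, CC[Si](CC)(CC)OS(=O)(=O)C(F)(F)F
Why: Silyl triflate silylation of the tertiary allylic alcohol; the bought stereocenter (C-8 of the target) is not touched.

**Step 2**
Reactants: 2 (3S)-3,7-dimethyl-3-(triethylsilyloxy)octa-1,6-diene
Product: 4 (4S)-4-methyl-4-(triethylsilyloxy)hex-5-enal, via secondary ozonide 3 (not isolated)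
Conditions: O3 (1 equiv, Sudan Red 7B end point), CH2Cl2, −78 °C; PPh3, −78 °C → rt
Reagents that add atoms: ozone, [O-][O+]=O
Why: Chemoselective ozonolysis, because the electron-rich trisubstituted alkene reacts much faster than the hindered monosubstituted vinyl group.

**Step 3**
Reactants: 4 (4S)-4-methyl-4-(triethylsilyloxy)hex-5-enal
Product: 5 (3S)-7-methoxy-3-methyl-3-(triethylsilyloxy)hepta-1,6-diene (E/Z mixture at the enol ether)
Conditions: [Ph3PCH2OMe]Cl, KN(SiMe3)2, THF, 0 °C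
Reagents that add atoms: (methoxymethyl)triphenylphosphonium chloride, COC[P+](c1ccccc1)(c1ccccc1)c1ccccc1.[Cl-]
Why: Wittig methoxymethylenation adds the one carbon that becomes C-1 of the ring system.

**Step 4**
Reactants: 5 (3S)-7-methoxy-3-methyl-3-(triethylsilyloxy)hepta-1,6-diene
Product: 6 methyl (5S)-5-methyl-5-(triethylsilyloxy)hept-6-enoate
Conditions: (C5H5NH)[CrO3Cl], NaOAc, CH2Cl2, rt
Reagents that add atoms: pyridinium chlorochromate, [O-][Cr](=O)(=O)Cl.c1cc[nH+]cc1
Why: Chlorochromate oxidation of an enol ether gives the homologated ester directly (Piancatelli oxidation); the tertiary silyl ether cannot be oxidised.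

**Step 5**
Reactants: 7 ethyl (triphenylphosphoranylidene)acetate; 8 allyl bromide
Product: 10 ethyl 2-(triphenylphosphoranylidene)pent-4-enoate, via phosphonium bromide 9 (not isolated)
Conditions: CHCl3, reflux; then 2 M NaOH, CH2Cl2, 0 °C
Reagents that add atoms: none
Why: C-Alkylation of the stabilised ylide followed by deprotonation of the salt gives the α-allyl ylide.

**Step 6**
Reactants: 10 ethyl 2-(triphenylphosphoranylidene)pent-4-enoate; 11 (S)-glyceraldehyde acetonide
Product: 12 ethyl (2E)-2-{[(4R)-2,2-dimethyl-1,3-dioxolan-4-yl]methylidene}pent-4-enoate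
Conditions: CH2Cl2, rt
Reagents that add atoms: none
Why: Wittig olefination with an α-branched stabilised ylide is E-selective (ester trans to the dioxolane) and its neutral conditions do not epimerise the α-alkoxy aldehyde.

**Step 7**
Reactants: 12 ethyl (2E)-2-{[(4R)-2,2-dimethyl-1,3-dioxolan-4-yl]methylidene}pent-4-enoate
Product: 13 (2E)-2-{[(4R)-2,2-dimethyl-1,3-dioxolan-4-yl]methylidene}pent-4-en-1-ol
Conditions: iBu2AlH, CH2Cl2, −78 °C; aq. potassium sodium tartrate
Reagents that add atoms: none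
Why: 1,2-Reduction of the enoate by the aluminium hydride gives the allylic alcohol with the alkene geometry retained.

**Step 8**
Reactants: 6 methyl (5S)-5-methyl-5-(triethylsilyloxy)hept-6-enoate; 13 (2E)-2-{[(4R)-2,2-dimethyl-1,3-dioxolan-4-yl]methylidene}pent-4-en-1-ol
Product: 14 (2E)-2-{[(4R)-2,2-dimethyl-1,3-dioxolan-4-yl]methylidene}pent-4-en-1-yl (5S)-5-methyl-5-(triethylsilyloxy)hept-6-enoate
Conditions: ClBu2SnOSnBu2Cl (5 mol %), toluene, reflux, 4 Å sieves
Reagents that add atoms: none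
Why: Neutral distannoxane-catalysed transesterification (Otera), driven by methanol removal, tolerates the acetonide and the silyl ether.

**Step 9**
Reactants: 14 (2E)-2-{[(4R)-2,2-dimethyl-1,3-dioxolan-4-yl]methylidene}pent-4-en-1-yl (5S)-5-methyl-5-(triethylsilyloxy)hept-6-enoate
Product: 17 (2S,3R)-3-[(4R)-2,2-dimethyl-1,3-dioxolan-4-yl]-4-methylidene-2-[(3S)-3-methyl-3-(triethylsilyloxy)pent-4-en-1-yl]hept-6-enoic acid, via trimethylsilyl ketene acetal 15 (not isolated), via trimethylsilyl ester 16 (not isolated)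
Conditions: LiN(iPr)2, Me3SiCl, THF, −78 → 60 °C; then K2CO3, MeOH–H2O; citric acid to pH 4
Reagents that add atoms: none
Why: Ireland–Claisen [3,3] rearrangement through a chair, in which the (E)-ketene acetal and (E)-alkene give the anti pair and the 1,1-disubstituted alkene; the new bond forms on the alkene face anti to the dioxolane C–O bond (dioxolane C–H in the alkene plane to avoid 1,3-allylic strain with the cis allyl group), so the bought acetonide center sets C-3 and, through the chair, C-2.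

**Step 10**
Reactants: 17 (2S,3R)-3-[(4R)-2,2-dimethyl-1,3-dioxolan-4-yl]-4-methylidene-2-[(3S)-3-methyl-3-(triethylsilyloxy)pent-4-en-1-yl]hept-6-enoic acid
Product: 20 (3S,4R)-3-[(3S)-3-hydroxy-3-methylpent-4-en-1-yl]-4-(penta-1,4-dien-2-yl)oxolan-2-one, via aldehyde acid 18 (not isolated), via hydroxy acid 19 (not isolated)
Conditions: H5IO6, EtOAc, 0 °C → rt; then NaBH4, EtOH, 0 °C; then AcOH–THF–H2O (3:1:1), 45 °C
Reagents that add atoms: none
Why: Periodic acid hydrolyses the terminal acetonide and cleaves the glycol (the aldehyde is held as its hydroxylactone by the neighbouring acid), and borohydride reduction with acid-promoted lactonisation and desilylation gives the trans-3,4-disubstituted γ-lactone, which is also the thermodynamic epimer at enolisable C-3.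

**Step 11**
Reactants: 20 (3S,4R)-3-[(3S)-3-hydroxy-3-methylpent-4-en-1-yl]-4-(penta-1,4-dien-2-yl)oxolan-2-one
Product: 21 (3aR,6Z,8S,10aS)-8-hydroxy-8-methyl-4-methylidene-3,3a,4,5,8,9,10,10a-octahydro-1H-cyclonona[c]furan-1-one
Conditions: second-generation Hoveyda–Grubbs catalyst RuCl2(H2IMes)(=CH–C6H4-2-OiPr) (10 mol %), toluene (1 mM), 80 °C, argon sparge
Reagents that add atoms: none
Why: Ring-closing metathesis, in which the carbene loads on the unhindered allyl terminus and closes onto the carbinol vinyl group (assisted by the free allylic OH); the nine-membered ring can hold only the Z alkene and no stereocenter is touched.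

**Step 12**
Reactants: 21 (3aR,6Z,8S,10aS)-8-hydroxy-8-methyl-4-methylidene-3,3a,4,5,8,9,10,10a-octahydro-1H-cyclonona[c]furan-1-one
Product: 22 (3aR,6Z,8S,10aS)-8-methyl-1,4-dimethylidene-3,3a,4,5,8,9,10,10a-octahydro-1H-cyclonona[c]furan-8-ol
Conditions: Cp2TiMe2 (3 equiv), toluene, 70 °C, dark; basic alumina filtration
Reagents that add atoms: dimethyltitanocene, [CH3-].[CH3-].c1cc[cH-]c1.c1cc[cH-]c1.[Ti+4]
Why: Petasis methylenation converts the lactone carbonyl into the exocyclic enol ether under non-basic conditions, so C-10a is not epimerised; the excess reagent covers the free hydroxyl.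

**Step 13**
Reactants: 23 3-methylbut-2-enal
Product: 24 (1E)-1-iodo-4-methylpenta-1,3-diene
Conditions: CrCl2, CHI3, THF, 0 °C
Reagents that add atoms: iodoform, IC(I)I
Why: Takai olefination gives the (E)-iodoalkene selectively.

**Step 14**
Reactants: 22 (3aR,6Z,8S,10aS)-8-methyl-1,4-dimethylidene-3,3a,4,5,8,9,10,10a-octahydro-1H-cyclonona[c]furan-8-ol; 24 (1E)-1-iodo-4-methylpenta-1,3-diene
Product: 28 (1R,3aR,6Z,8S,10aS)-1-(hydroxymethyl)-8-methyl-4-methylidene-1-[(1E)-4-methylpenta-1,3-dien-1-yl]-3,3a,4,5,8,9,10,10a-octahydro-1H-cyclonona[c]furan-8-ol, via dienyllithium 25 (not isolated), via dienyl(dimethyl)alane 26 (not isolated), via spiro-epoxide 27 (not isolated)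
Conditions: 24, t-BuLi (2 equiv), Et2O, −78 °C, then Me2AlCl; separately 22, dimethyldioxirane (1.05 equiv), CH2Cl2, −78 °C, evaporate cold; combine (4 equiv alane), CH2Cl2, −78 → −30 °C
Reagents that add atoms: dimethyldioxirane, CC1(C)OO1
Why: The dioxirane epoxidises only the electron-rich enol ether, on the face opposite the adjacent C-10a–C-10 bond, and the alkenylalane ionises the anomeric C–O bond and delivers the dienyl group to that same face (epoxide opening with retention), which places the dienyl trans to C-10 at the new quaternary center and frees the CH2OH.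

**Step 15**
Reactants: 28 (1R,3aR,6Z,8S,10aS)-1-(hydroxymethyl)-8-methyl-4-methylidene-1-[(1E)-4-methylpenta-1,3-dien-1-yl]-3,3a,4,5,8,9,10,10a-octahydro-1H-cyclonona[c]furan-8-ol; 29 octadecanoyl chloride
Product: 30 CNP0274030.1
Conditions: pyridine, DMAP (cat.), CH2Cl2, 0 °C
Reagents that add atoms: none
Why: Acylation occurs only at the primary alcohol; the tertiary allylic alcohol is inert under these conditions.

**Compound list**
1 | (S)-(+)-linalool | C=C[C@@](C)(O)CCC=C(C)C | starting material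
2 | (3S)-3,7-dimethyl-3-(triethylsilyloxy)octa-1,6-diene | C=C[C@@](C)(O[Si](CC)(CC)CC)CCC=C(C)C | intermediate
3 | secondary ozonide of 2 (5,5-dimethyl-1,2,4-trioxolane, ring carbon unassigned) | C=C[C@@](C)(O[Si](CC)(CC)CC)CCC1OOC(C)(C)O1 | intermediate
4 | (4S)-4-methyl-4-(triethylsilyloxy)hex-5-enal | C=C[C@@](C)(O[Si](CC)(CC)CC)CCC=O | intermediate
5 | (3S)-7-methoxy-3-methyl-3-(triethylsilyloxy)hepta-1,6-diene (E/Z mixture) | C=C[C@@](C)(O[Si](CC)(CC)CC)CCC=COC | intermediate
6 | methyl (5S)-5-methyl-5-(triethylsilyloxy)hept-6-enoate | C=C[C@@](C)(O[Si](CC)(CC)CC)CCCC(=O)OC | intermediate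
7 | ethyl (triphenylphosphoranylidene)acetate | CCOC(=O)C=P(c1ccccc1)(c1ccccc1)c1ccccc1 | starting material
8 | allyl bromide | C=CCBr | starting material
9 | (1-ethoxy-1-oxopent-4-en-2-yl)triphenylphosphonium bromide | CCOC(=O)C(CC=C)[P+](c1ccccc1)(c1ccccc1)c1ccccc1.[Br-] | intermediate
10 | ethyl 2-(triphenylphosphoranylidene)pent-4-enoate | CCOC(=O)C(CC=C)=P(c1ccccc1)(c1ccccc1)c1ccccc1 | intermediate
11 | (S)-glyceraldehyde acetonide, (4S)-2,2-dimethyl-1,3-dioxolane-4-carbaldehyde | O=C[C@@H]1COC(C)(C)O1 | starting material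
12 | ethyl (2E)-2-{[(4R)-2,2-dimethyl-1,3-dioxolan-4-yl]methylidene}pent-4-enoate | CCOC(=O)/C(CC=C)=C/[C@@H]1COC(C)(C)O1 | intermediate
13 | (2E)-2-{[(4R)-2,2-dimethyl-1,3-dioxolan-4-yl]methylidene}pent-4-en-1-ol | OC/C(CC=C)=C/[C@@H]1COC(C)(C)O1 | intermediate
14 | (2E)-2-{[(4R)-2,2-dimethyl-1,3-dioxolan-4-yl]methylidene}pent-4-en-1-yl (5S)-5-methyl-5-(triethylsilyloxy)hept-6-enoate | C=C[C@@](C)(O[Si](CC)(CC)CC)CCCC(=O)OC/C(CC=C)=C/[C@@H]1COC(C)(C)O1 | intermediate
15 | trimethylsilyl ketene acetal of 14 (chain cis to the allyloxy oxygen) | C=C[C@@](C)(O[Si](CC)(CC)CC)CC/C=C(/O[Si](C)(C)C)OC/C(CC=C)=C/[C@@H]1COC(C)(C)O1 | intermediate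
16 | trimethylsilyl ester of 17 | C=CCC(=C)[C@H]([C@@H]1COC(C)(C)O1)[C@H](CC[C@](C)(O[Si](CC)(CC)CC)C=C)C(=O)O[Si](C)(C)C | intermediate
17 | (2S,3R)-3-[(4R)-2,2-dimethyl-1,3-dioxolan-4-yl]-4-methylidene-2-[(3S)-3-methyl-3-(triethylsilyloxy)pent-4-en-1-yl]hept-6-enoic acid | C=CCC(=C)[C@H]([C@@H]1COC(C)(C)O1)[C@H](CC[C@](C)(O[Si](CC)(CC)CC)C=C)C(=O)O | intermediate
18 | (2S,3R)-3-formyl-4-methylidene-2-[(3S)-3-methyl-3-(triethylsilyloxy)pent-4-en-1-yl]hept-6-enoic acid (in equilibrium with its hydroxylactone) | C=CCC(=C)[C@H](C=O)[C@H](CC[C@](C)(O[Si](CC)(CC)CC)C=C)C(=O)O | intermediate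
19 | (2S,3R)-3-(hydroxymethyl)-4-methylidene-2-[(3S)-3-methyl-3-(triethylsilyloxy)pent-4-en-1-yl]hept-6-enoic acid | C=CCC(=C)[C@H](CO)[C@H](CC[C@](C)(O[Si](CC)(CC)CC)C=C)C(=O)O | intermediate
20 | (3S,4R)-3-[(3S)-3-hydroxy-3-methylpent-4-en-1-yl]-4-(penta-1,4-dien-2-yl)oxolan-2-one | O=C1OC[C@@H](C(=C)CC=C)[C@@H]1CC[C@](C)(O)C=C | intermediate
21 | (3aR,6Z,8S,10aS)-8-hydroxy-8-methyl-4-methylidene-3,3a,4,5,8,9,10,10a-octahydro-1H-cyclonona[c]furan-1-one | C=C1C/C=C\[C@@](C)(O)CC[C@H]2[C@H]1COC2=O | intermediate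
22 | (3aR,6Z,8S,10aS)-8-methyl-1,4-dimethylidene-3,3a,4,5,8,9,10,10a-octahydro-1H-cyclonona[c]furan-8-ol | C=C1C/C=C\[C@@](C)(O)CC[C@H]2[C@H]1COC2=C | intermediate
23 | 3-methylbut-2-enal | CC(C)=CC=O | starting material
24 | (1E)-1-iodo-4-methylpenta-1,3-diene | I/C=C/C=C(C)C | intermediate
25 | [(1E)-4-methylpenta-1,3-dien-1-yl]lithium | [Li]/C=C/C=C(C)C | intermediate
26 | dimethyl[(1E)-4-methylpenta-1,3-dien-1-yl]alane | C[Al](C)/C=C/C=C(C)C | intermediate
27 | spiro-epoxide of 22 at C-1 (epoxide oxygen on the face opposite the C-10a–C-10 bond) | C=C1C/C=C\[C@@](C)(O)CC[C@H]2[C@H]1CO[C@@]2(O3)C3 | intermediate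
28 | (1R,3aR,6Z,8S,10aS)-1-(hydroxymethyl)-8-methyl-4-methylidene-1-[(1E)-4-methylpenta-1,3-dien-1-yl]-3,3a,4,5,8,9,10,10a-octahydro-1H-cyclonona[c]furan-8-ol | C=C1C/C=C\[C@@](C)(O)CC[C@H]2[C@H]1CO[C@@]2(/C=C/C=C(C)C)CO | intermediate
29 | octadecanoyl chloride | CCCCCCCCCCCCCCCCCC(=O)Cl | starting material
30 | CNP0274030.1, {(1R,3aR,6Z,8S,10aS)-8-hydroxy-8-methyl-4-methylidene-1-[(1E)-4-methylpenta-1,3-dien-1-yl]-3,3a,4,5,8,9,10,10a-octahydro-1H-cyclonona[c]furan-1-yl}methyl octadecanoate | C=C1C/C=C\[C@@](C)(O)CC[C@H]2[C@H]1CO[C@@]2(/C=C/C=C(C)C)COC(=O)CCCCCCCCCCCCCCCCC | target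

**Step count**
Total: 15 steps. Longest linear sequence: 11 steps (1–4, 8–12, 14, 15).

**Steps most likely to fail**

*Step 9 (facial control of the Ireland–Claisen by the acyclic dioxolane).* If the diastereofacial ratio is poor, C-3a can be set by conjugate addition to a butenolide instead. This fallback sets out from aldehyde 4 and comes back at lactone 20.
- NaClO2 oxidation of 4 gives (4S)-4-methyl-4-(triethylsilyloxy)hex-5-enoic acid F1.
- Iododecarboxylation (PhI(OAc)2, I2, hν) gives (3S)-5-iodo-3-methyl-3-(triethylsilyloxy)pent-1-ene F2.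
- Lithium di(penta-1,4-dien-2-yl)cuprate with Me3SiCl adds to commercial (S)-5-[(tert-butyldimethylsilyloxy)methyl]furan-2(5H)-one anti to the C-5 group, giving (4R,5S)-5-[(tert-butyldimethylsilyloxy)methyl]-4-(penta-1,4-dien-2-yl)oxolan-2-one F3.
- LiOH, Bu4NF, NaIO4, NaBH4 and then acid excise the carbinol carbon and reclose the ring to (4R)-4-(penta-1,4-dien-2-yl)oxolan-2-one F4.
- The lithium enolate of F4 is alkylated by F2 (DMPU) trans to the C-4 group, giving (3S,4R)-3-[(3S)-3-methyl-3-(triethylsilyloxy)pent-4-en-1-yl]-4-(penta-1,4-dien-2-yl)oxolan-2-one F5.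
- AcOH–THF–H2O then gives lactone 20.

*Step 11 (nine-membered ring closure).* The risks are oligomers and a competing seven-membered closure onto the 1,1-disubstituted alkene. The fallback reverses the order of ring closure and rearrangement; it sets out from ester 14, which has no 1,1-disubstituted alkene yet, and comes back at lactone 21.
- Metathesis of 14 with the same RuCl2(H2IMes)(=CH–C6H4-2-OiPr) catalyst at high dilution gives, after separation of the E isomer, (6S,7Z)-10-{(E)-[(4R)-2,2-dimethyl-1,3-dioxolan-4-yl]methylidene}-6-methyl-6-(triethylsilyloxy)-1-oxacycloundec-7-en-2-one F6.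
- A ring-contracting Ireland–Claisen rearrangement (LiN(iPr)2, Me3SiCl, THF, then heat) forms the cyclononene directly as (1S,2R,5Z,7S)-2-[(4R)-2,2-dimethyl-1,3-dioxolan-4-yl]-7-methyl-3-methylidene-7-(triethylsilyloxy)cyclonon-5-ene-1-carboxylic acid F7.
- The conditions of step 10 convert F7 into lactone 21; any cis-fused lactone is equilibrated with DBU.

*Step 14 (epoxidation and alane opening at a very acid-labile anomeric center).* The fallback builds the quaternary center by carbonyl addition and ring closure; it sets out from lactone 21 and comes back at diol 28.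
- Dienyllithium 25 (2.2 equiv, −78 °C) adds once to give (2E)-1-[(1S,4S,5Z,9R)-4-hydroxy-9-(hydroxymethyl)-4-methyl-8-methylidenecyclonon-5-en-1-yl]-5-methylhexa-2,4-dien-1-one F8.
- I2, PPh3 and imidazole convert the primary alcohol into (2E)-1-[(1S,4S,5Z,9R)-4-hydroxy-9-(iodomethyl)-4-methyl-8-methylidenecyclonon-5-en-1-yl]-5-methylhexa-2,4-dien-1-one F9.
- (iPrO)Me2SiCH2MgCl with CeCl3 adds 1,2 to the ketone under Felkin control, and the alkoxide displaces the iodide on warming to give (1R,3aR,6Z,8S,10aS)-1-{[dimethyl(propan-2-yloxy)silyl]methyl}-8-methyl-4-methylidene-1-[(1E)-4-methylpenta-1,3-dien-1-yl]-3,3a,4,5,8,9,10,10a-octahydro-1H-cyclonona[c]furan-8-ol F10.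
- Tamao oxidation (KF, KHCO3, H2O2) gives diol 28.

**Further compounds**
F1 | step 9 | (4S)-4-methyl-4-(triethylsilyloxy)hex-5-enoic acid | C=C[C@@](C)(O[Si](CC)(CC)CC)CCC(=O)O
F2 | step 9 | (3S)-5-iodo-3-methyl-3-(triethylsilyloxy)pent-1-ene | C=C[C@@](C)(O[Si](CC)(CC)CC)CCI
F3 | step 9 | (4R,5S)-5-[(tert-butyldimethylsilyloxy)methyl]-4-(penta-1,4-dien-2-yl)oxolan-2-one | O=C1C[C@H](C(=C)CC=C)[C@@H](CO[Si](C)(C)C(C)(C)C)O1
F4 | step 9 | (4R)-4-(penta-1,4-dien-2-yl)oxolan-2-one | O=C1C[C@H](C(=C)CC=C)CO1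
F5 | step 9 | (3S,4R)-3-[(3S)-3-methyl-3-(triethylsilyloxy)pent-4-en-1-yl]-4-(penta-1,4-dien-2-yl)oxolan-2-one | O=C1OC[C@@H](C(=C)CC=C)[C@@H]1CC[C@](C)(O[Si](CC)(CC)CC)C=C
F6 | step 11 | (6S,7Z)-10-{(E)-[(4R)-2,2-dimethyl-1,3-dioxolan-4-yl]methylidene}-6-methyl-6-(triethylsilyloxy)-1-oxacycloundec-7-en-2-one | O=C1CCC[C@](C)(O[Si](CC)(CC)CC)/C=C\C/C(=C\[C@@H]2COC(C)(C)O2)CO1
F7 | step 11 | (1S,2R,5Z,7S)-2-[(4R)-2,2-dimethyl-1,3-dioxolan-4-yl]-7-methyl-3-methylidene-7-(triethylsilyloxy)cyclonon-5-ene-1-carboxylic acid | C=C1C/C=C\[C@@](C)(O[Si](CC)(CC)CC)CC[C@H](C(=O)O)[C@H]1[C@@H]2COC(C)(C)O2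
F8 | step 14 | (2E)-1-[(1S,4S,5Z,9R)-4-hydroxy-9-(hydroxymethyl)-4-methyl-8-methylidenecyclonon-5-en-1-yl]-5-methylhexa-2,4-dien-1-one | C=C1C/C=C\[C@@](C)(O)CC[C@H](C(=O)/C=C/C=C(C)C)[C@H]1CO
F9 | step 14 | (2E)-1-[(1S,4S,5Z,9R)-4-hydroxy-9-(iodomethyl)-4-methyl-8-methylidenecyclonon-5-en-1-yl]-5-methylhexa-2,4-dien-1-one | C=C1C/C=C\[C@@](C)(O)CC[C@H](C(=O)/C=C/C=C(C)C)[C@H]1CI
F10 | step 14 | (1R,3aR,6Z,8S,10aS)-1-{[dimethyl(propan-2-yloxy)silyl]methyl}-8-methyl-4-methylidene-1-[(1E)-4-methylpenta-1,3-dien-1-yl]-3,3a,4,5,8,9,10,10a-octahydro-1H-cyclonona[c]furan-8-ol | C=C1C/C=C\[C@@](C)(O)CC[C@H]2[C@H]1CO[C@@]2(/C=C/C=C(C)C)C[Si](C)(C)OC(C)C
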